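The arene is numbered C1 (acetyl-bearing), C2 and C4 (hydroxyl-bearing), C6 (chain-bearing).
Retrosynthesis: the arene goes back to a cyclohexane-1,3-dione that keeps the C1 acetyl and has an extra ester on C5. That ring is cut at C5–C6 (conjugate addition) and C3–C4 (Claisen), the alkylidene diketone at C1=C6 (Knoevenagel), and the chain at its terminal CH2–phenyl bond.
Enabling feature: C1 and C6 with acetyl and chain are an alkylidene acetylacetone in disguise, C2–C3 are its second acetyl group, and C4–C5 are two carbons of a malonate.
Forward: the phenylundecyl chain is built first (copper-catalysed Grignard coupling, oxidation) and condensed with acetylacetone; the only new ring closes in step 4.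
Endgame: the ring is aromatized with bromine while the ester is still in place; saponification and decarboxylation then remove the ester.
Stereochemistry: the target has no stereocentre; the three ring centres formed in step 4 are erased on aromatization, and the Knoevenagel alkene has no geometry because its two acyl groups are identical.

Key step: step 4

Assumption: phenylmagnesium bromide is bought as a THF solution; metal alkoxides, enolates, phenoxides and carboxylates that are merely reprotonated on work-up count as ionized forms of the neutral compounds; the polycarbonyl ring compounds are drawn as keto tautomers although they should be largely enolized.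

Step 1
Reactants: 1 11-bromoundecan-1-ol; 2 phenylmagnesium bromide
Product: 3 11-phenylundecan-1-ol
Conditions: 2 (2.5 equiv), Li2CuCl4 (3 mol %), THF/NMP, −10 °C to rt; then 1 M HCl
Reagents that add atoms: none
Why: Copper-catalysed (Kochi-type) cross-coupling of an aryl Grignard reagent with a primary alkyl bromide, in which the first equivalent of 2 only deprotonates the hydroxyl group and the resulting magnesium alkoxide is a spectator.

Step 2
Reactants: 3 11-phenylundecan-1-ol
Product: 4 11-phenylundecanal
Conditions: TEMPO (1 mol %), KBr (10 mol %), aq NaOCl (1.1 equiv), NaHCO3, CH2Cl2/H2O, 0 °C
Reagents that add atoms: none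
Why: Anelli oxidation, in which the oxoammonium salt formed from TEMPO and hypochlorite takes the primary alcohol to the aldehyde and, in the buffered two-phase system at 0 °C, should neither carry it on to the acid nor touch the benzylic position.

Step 3
Reactants: 4 11-phenylundecanal; 5 pentane-2,4-dione
Product: 6 3-(11-phenylundecylidene)pentane-2,4-dione
Conditions: TiCl4 (2.0 equiv), pyridine (4.0 equiv), THF, 0 °C to rt
Reagents that add atoms: none
Why: Knoevenagel condensation in its TiCl4/pyridine form, in which a titanium diketonate adds to the aldehyde and titanium binds the water irreversibly at 0 °C, which should hold back both a second addition of 5 and migration of the double bond, and which raises no question of alkene geometry because the two acyl groups are identical.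

Step 4
Reactants: 6 3-(11-phenylundecylidene)pentane-2,4-dione; 7 dimethyl malonate
Product: 9 methyl 3-acetyl-4,6-dioxo-2-(10-phenyldecyl)cyclohexane-1-carboxylate (enolized diastereomer mixture), via malonate Michael adduct 8 (not isolated)
Conditions: NaOMe (0.2 equiv), MeOH, 0 °C to rt; then NaOMe (2.5 equiv), reflux; then 1 M HCl
Reagents that add atoms: none
Why: Sodiomalonate adds in conjugate fashion to the doubly activated alkene of 6 and forms the C5–C6 bond (arene numbering), giving 8 as its diketone enolate; at reflux with excess methoxide the small equilibrium share of an acetyl methyl enolate attacks one malonate ester carbonyl, forms the C3–C4 bond and expels methoxide. The closest known reaction type is the Michael–Claisen (dimedone-type) annulation of malonates with α,β-unsaturated methyl ketones, here run on an enone that carries a second acetyl group on its α-carbon. The one ring closes by a 6-(enolendo)-exo-trig Claisen (Dieckmann-type) acylation and should be pulled to completion by deprotonation of the strongly acidic cyclic 1,3-dione. The three ring carbons that bear ester, chain and acetyl become stereogenic, but none needs control, since two are enolizable and all three turn sp2 in step 5. The selectivity needed is C-acylation by an acetyl methyl group in preference to aldol chemistry, O-acylation or loss of acetyl: the two acetyl groups of 8 are equivalent, every aldol alternative would close a four-membered ring, an enol lactone from O-acylation is reopened by methoxide, and the diketone rests as an enolate that resists attack at its carbonyl carbons. A second, bridging Claisen closure onto the remaining ester is not expected to persist, because its bicyclo[3.3.1] product would hold β-dicarbonyl bridgeheads that cannot enolize without a bridgehead double bond and would be cleaved again by methoxide.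

Step 5
Reactants: 9 methyl 3-acetyl-4,6-dioxo-2-(10-phenyldecyl)cyclohexane-1-carboxylate
Product: 11 methyl 3-acetyl-4,6-dihydroxy-2-(10-phenyldecyl)benzoate, via bromo dione 10 (not isolated)
Conditions: Br2 (1.0 equiv), DMF, 0 °C, dark; then 80 °C
Reagents that add atoms: none
Why: Bromination–dehydrobromination aromatization known for 2,4-dioxocyclohexanecarboxylates, in which bromine enters the enolized dione at the carbon between the two ring ketones and, on warming, HBr is lost through the enol (if need be after HBr-mediated relay of the bromine to a carbon next to the chain-bearing CH) to a dienone that tautomerizes to the resorcinol, whose two acyl substituents should temper further ring bromination.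

Step 6
Reactants: 11 methyl 3-acetyl-4,6-dihydroxy-2-(10-phenyldecyl)benzoate
Product: 13 1-[2,4-dihydroxy-6-(10-phenyldecyl)phenyl]ethan-1-one, via resorcylic acid 12 (not isolated)
Conditions: NaOH (5 equiv), MeOH/H2O, reflux, N2; then 2 M HCl to pH 2, 50 °C
Reagents that add atoms: none
Why: Saponification of the hindered ester followed by protodecarboxylation of the resulting β-resorcylic acid, whose carboxyl-bearing carbon is ortho and para to the two hydroxyls and is twisted out of plane by the flanking chain, so that ipso protonation and loss of CO2 should occur on gentle warming in dilute acid, conditions under which the aryl methyl ketone is not expected to be cleaved.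

Compound list
1 | 11-bromoundecan-1-ol | OCCCCCCCCCCCBr | starting material
2 | phenylmagnesium bromide | Br[Mg]c1ccccc1 | starting material
3 | 11-phenylundecan-1-ol | OCCCCCCCCCCCc1ccccc1 | intermediate
4 | 11-phenylundecanal | O=CCCCCCCCCCCc1ccccc1 | intermediate
5 | pentane-2,4-dione | CC(=O)CC(C)=O | starting material
6 | 3-(11-phenylundecylidene)pentane-2,4-dione | CC(=O)C(=CCCCCCCCCCCc1ccccc1)C(C)=O | intermediate
7 | dimethyl malonate | COC(=O)CC(=O)OC | starting material
8 | dimethyl 2-[2-acetyl-3-oxo-1-(10-phenyldecyl)butyl]propanedioate (racemic, not isolated) | COC(=O)C(C(=O)OC)C(CCCCCCCCCCc1ccccc1)C(C(C)=O)C(C)=O | intermediate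
9 | methyl 3-acetyl-4,6-dioxo-2-(10-phenyldecyl)cyclohexane-1-carboxylate (diastereomer mixture, stereocentres transient) | COC(=O)C1C(=O)CC(=O)C(C(C)=O)C1CCCCCCCCCCc1ccccc1 | intermediate
10 | methyl 3-acetyl-5-bromo-4,6-dioxo-2-(10-phenyldecyl)cyclohexane-1-carboxylate (diastereomer mixture, not isolated) | COC(=O)C1C(=O)C(Br)C(=O)C(C(C)=O)C1CCCCCCCCCCc1ccccc1 | intermediate
11 | methyl 3-acetyl-4,6-dihydroxy-2-(10-phenyldecyl)benzoate | COC(=O)c1c(O)cc(O)c(C(C)=O)c1CCCCCCCCCCc1ccccc1 | intermediate
12 | 3-acetyl-4,6-dihydroxy-2-(10-phenyldecyl)benzoic acid (not isolated) | OC(=O)c1c(O)cc(O)c(C(C)=O)c1CCCCCCCCCCc1ccccc1 | intermediate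
13 | 1-[2,4-dihydroxy-6-(10-phenyldecyl)phenyl]ethan-1-one | CC(=O)c1c(O)cc(O)cc1CCCCCCCCCCc1ccccc1 | target

Total step count: 6. Longest linear sequence: 6 steps (1 to 13); 2, 5 and 7 are bought.

Steps most likely to fail

Step 4. Methoxide may attack an acetyl carbonyl of the open-chain adduct (retro-Claisen loss of methyl acetate) before the ring has closed, or the closure may stall because both acidic sites rest as unreactive enolates. The fallback sets out from 6 and comes back at 13. It replaces the malonate by a mono-ester donor, adds it irreversibly under Lewis acid catalysis, and closes the ring with a base too hindered to attack a carbonyl. Mukaiyama–Michael addition of commercial 1-(tert-butyldimethylsilyloxy)-1-methoxyethene to 6 (Sc(OTf)3, 5 mol %, CH2Cl2, −78 to 0 °C) should give the silyl enol ether methyl 4-acetyl-5-[(tert-butyldimethylsilyl)oxy]-3-(10-phenyldecyl)hex-4-enoate F1, which is not isolated. Work-up with 1 M HCl should release methyl 4-acetyl-5-oxo-3-(10-phenyldecyl)hexanoate F2. Heating F2 with KOtBu (2.5 equiv) in THF/t-BuOH, then acidifying, should close the same C3–C4 bond by Claisen acylation, as in the technical cyclization of 5-oxohexanoate esters, and give 4-acetyl-5-(10-phenyldecyl)cyclohexane-1,3-dione F3. This dione has no ester to remove; catalytic dehydrogenation (10 % Pd/C, mesitylene, reflux, argon sweep) should take it directly to 13.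

Step 3. A second molecule of 5 may add to the freshly formed alkylidene diketone, and the double bond may drift out of conjugation during reaction or purification. The fallback sets out from 4 and comes back at 9. The roles of the two C–H acids are exchanged: Knoevenagel condensation of 4 with 7 (piperidine/AcOH cat., toluene, Dean–Stark) should give dimethyl 2-(11-phenylundecylidene)propanedioate F4, a less electrophilic and more robust acceptor. Addition of the sodium enolate of 5 (NaOMe, MeOH, 0 °C to rt) should then form the C1–C6 bond and give the same open-chain adduct 8 in the flask. More NaOMe at reflux, as in step 4, should close it to 9.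

Step 5. Bromination may spill over to the free ring position between the hydroxyls or to the acetyl methyl group, and loss of HBr may be incomplete. The fallback sets out from 9 and comes back at 13. It removes the ester first and aromatizes without halogen. Saponification of 9 (aq NaOH/MeOH, reflux) should give 3-acetyl-4,6-dioxo-2-(10-phenyldecyl)cyclohexane-1-carboxylic acid F5, which is not isolated; acidification with HCl and warming to 60 °C should decarboxylate it to 4-acetyl-5-(10-phenyldecyl)cyclohexane-1,3-dione F3, the compound also reached in the fallback to step 4. Dehydrogenation over 10 % Pd/C in refluxing mesitylene should then give 13.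

Further compounds
F1 | step 4 | methyl 4-acetyl-5-[(tert-butyldimethylsilyl)oxy]-3-(10-phenyldecyl)hex-4-enoate (alkene geometry undefined, not isolated) | COC(=O)CC(CCCCCCCCCCc1ccccc1)C(C(C)=O)=C(C)O[Si](C)(C)C(C)(C)C
F2 | step 4 | methyl 4-acetyl-5-oxo-3-(10-phenyldecyl)hexanoate (racemic) | COC(=O)CC(CCCCCCCCCCc1ccccc1)C(C(C)=O)C(C)=O
F3 | step 4 | 4-acetyl-5-(10-phenyldecyl)cyclohexane-1,3-dione (diastereomer mixture) | CC(=O)C1C(=O)CC(=O)CC1CCCCCCCCCCc1ccccc1
F4 | step 3 | dimethyl 2-(11-phenylundecylidene)propanedioate | COC(=O)C(=CCCCCCCCCCCc1ccccc1)C(=O)OC
F5 | step 5 | 3-acetyl-4,6-dioxo-2-(10-phenyldecyl)cyclohexane-1-carboxylic acid (diastereomer mixture, not isolated) | OC(=O)C1C(=O)CC(=O)C(C(C)=O)C1CCCCCCCCCCc1ccccc1
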